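**Retrosynthetic overview**

1. Names used: ring X = central benzene ring, with carbons C-a (bears the ring CH2, C8), C-b (bears C8′), C-c (ether O), C-d (the only C–H), C-e (ether O), C-f (bears C8″) going round; ring B = the resorcinol ring inside the seven-membered ring; C7/C8, C7′/C8′ (dihydrofuran fused to the cycloheptane) and C7″/C8″ (other dihydrofuran) are the sp3 pairs. The target is 7S,7′S,8′S,7″R,8″R, and both dihydrofurans are trans.
2. Enabling feature: C-d–H of ring X lies between the two ether carbons C-c and C-e, and the two dihydrofurans (7′S,8′S and 7″R,8″R) are mirror images across the plane through C-a and C-d, so without the C7–ring B bond the trimer is meso.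
3. Last C–C disconnection: C7–ring B (cycloheptane), by a catalyst-controlled desymmetrising Friedel–Crafts closure of a meso 4-hydroxystilbene; only O-demethylation follows.
4. Key disconnection: both aryl–O bonds (O–C-c and O–C-e) at once. A meso diol on a 1,3-difluoro ring X is folded into both dihydrofurans by a base-triggered tandem double aryne etherification (ring X as a 1,3-benzdiyne equivalent, the fluorides as traceless activating groups).
5. The diol comes from a 2,6-dibromo-3,5-difluorostilbene by two Pd α-arylations with one deoxybenzoin and two dynamic kinetic transfer hydrogenations with catalysts of opposite hand. Ring order: the two dihydrofurans together, then the cycloheptane.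

Key step: step 11

**Route**

Step 1
Reactants: 1 3,5-difluorotoluene
Product: 2 2,6-dibromo-3,5-difluorotoluene
Conditions: Br2 (2.2 equiv), FeBr3 (5 mol %), CH2Cl2, 0 °C to rt, dark
Reagents that add atoms: bromine, BrBr
Why: Electrophilic aromatic bromination in which each fluorine directs para to itself and the methyl group ortho, so both bromines should enter the two positions flanking the methyl group (as in the dibromination of 1,3-difluorobenzene) and the position between the fluorines stays free.

Step 2
Reactants: 2 2,6-dibromo-3,5-difluorotoluene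
Product: 3 2,6-dibromo-3,5-difluorobenzyl bromide
Conditions: NBS (1.05 equiv), AIBN (cat.), PhCF3, 85 °C
Reagents that add atoms: N-bromosuccinimide, O=C1CCC(=O)N1Br
Why: Wohl–Ziegler radical bromination of the only benzylic C–H bonds; the electron-poor ring is inert to NBS.

Step 3
Reactants: 3 2,6-dibromo-3,5-difluorobenzyl bromide
Product: 4 diethyl (2,6-dibromo-3,5-difluorobenzyl)phosphonate
Conditions: P(OEt)3 (neat), 140 °C
Reagents that add atoms: triethyl phosphite, CCOP(OCC)OCC
Why: Michaelis–Arbuzov reaction of a primary benzylic bromide; the aryl bromides and fluorides do not react.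

Step 4
Reactants: 5 4-hydroxybenzaldehyde
Product: 6 4-(triisopropylsilyloxy)benzaldehyde
Conditions: TIPSCl, imidazole, DMF, rt
Reagents that add atoms: triisopropylsilyl chloride, CC(C)[Si](Cl)(C(C)C)C(C)C
Why: Silylation of the phenol; the bulky silyl ether should survive K3PO4 at 100 °C, formic acid/triethylamine and lithium amide, and is later removed by fluoride without acid.

Step 5
Reactants: 4 diethyl (2,6-dibromo-3,5-difluorobenzyl)phosphonate; 6 4-(triisopropylsilyloxy)benzaldehyde
Product: 7 (E)-2,6-dibromo-3,5-difluoro-4′-(triisopropylsilyloxy)stilbene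
Conditions: NaH, THF, 0 °C to rt
Reagents that add atoms: none
Why: Horner–Wadsworth–Emmons olefination of a semi-stabilised benzylic phosphonate anion, which should give the (E)-stilbene.

Step 6
Reactants: 8 4′-methoxyacetophenone; 9 1-bromo-3,5-dimethoxybenzene
Product: 10 2-(3,5-dimethoxyphenyl)-1-(4-methoxyphenyl)ethanone
Conditions: Pd(OAc)2 (1 mol %), XPhos (2 mol %), NaOt-Bu (2.2 equiv), toluene, 80 °C
Reagents that add atoms: none
Why: Palladium-catalysed α-arylation of a methyl ketone enolate (Buchwald–Hartwig type); the more acidic product is stored as its enolate, which limits diarylation.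

Step 7
Reactants: 7 (E)-2,6-dibromo-3,5-difluoro-4′-(triisopropylsilyloxy)stilbene (threefold excess, recovered); 10 2-(3,5-dimethoxyphenyl)-1-(4-methoxyphenyl)ethanone
Product: 11 racemic 2-{3-bromo-4,6-difluoro-2-[(E)-2-(4-triisopropylsilyloxyphenyl)ethenyl]phenyl}-2-(3,5-dimethoxyphenyl)-1-(4-methoxyphenyl)ethanone
Conditions: Pd2(dba)3 (2.5 mol %), XPhos (6 mol %), K3PO4 (2.5 equiv), toluene, 100 °C
Reagents that add atoms: none
Why: Palladium-catalysed α-arylation of the deoxybenzoin enolate at one of the two equivalent aryl bromides; the excess of 7 limits double coupling, and C8′ is formed without control because it stays enolisable.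

Step 8
Reactants: 11 racemic mono-arm ketone
Product: 12 (1S,2S)-2-{3-bromo-4,6-difluoro-2-[(E)-2-(4-triisopropylsilyloxyphenyl)ethenyl]phenyl}-2-(3,5-dimethoxyphenyl)-1-(4-methoxyphenyl)ethanol (C1 = C7′, C2 = C8′)
Conditions: RuCl(p-cymene)[(S,S)-TsDPEN] (2 mol %), HCO2H/Et3N (2:5), DMF, 40 °C
Reagents that add atoms: none
Why: Noyori asymmetric transfer hydrogenation with dynamic kinetic resolution: the (S,S)-catalyst should give the (S)-carbinol C7′, and of the two rapidly interconverting C8′ epimers the one that reacts in the Felkin–Anh sense (ring X as the large group anti to hydride) should be consumed, giving the (7′S,8′S) diastereomer that a trans-dihydrofuran needs.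

Step 9
Reactants: 12 (1S,2S)-alcohol; 10 2-(3,5-dimethoxyphenyl)-1-(4-methoxyphenyl)ethanone
Product: 13 hydroxy ketone: 12 in which the aryl bromide is replaced by a 1-(3,5-dimethoxyphenyl)-2-(4-methoxyphenyl)-2-oxoethyl group (both C8″ epimers, interconverting)
Conditions: Pd2(dba)3 (2.5 mol %), XPhos (6 mol %), K3PO4 (2.5 equiv), toluene, 100 °C
Reagents that add atoms: none
Why: Second palladium-catalysed ketone α-arylation at the remaining aryl bromide; K3PO4 deprotonates only the ketone and not the secondary alcohol, so neither C–O coupling nor fluoride displacement should occur here.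

Step 10
Reactants: 13 hydroxy ketone
Product: 14 meso diol: 1,3-difluoro ring X with the (E)-4-(triisopropylsilyloxy)styryl group on C-a, the (1S,2S)-1-(3,5-dimethoxyphenyl)-2-hydroxy-2-(4-methoxyphenyl)ethyl group on C-b and its (1R,2R) mirror image on C-f
Conditions: RuCl(p-cymene)[(R,R)-TsDPEN] (2 mol %), HCO2H/Et3N (2:5), DMF, 40 °C
Reagents that add atoms: none
Why: The same dynamic kinetic transfer hydrogenation with the enantiomeric catalyst should write the mirror-image (7″R,8″R) arm under catalyst control, remote from the first arm, so that the product is the meso diol.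

Step 11
Reactants: 14 meso diol
Product: 17 meso (2S,3S,5R,6R)-3,5-bis(3,5-dimethoxyphenyl)-2,6-bis(4-methoxyphenyl)-4-[(E)-2-(4-triisopropylsilyloxyphenyl)ethenyl]-2,3,5,6-tetrahydrobenzo[1,2-b:5,4-b′]difuran, via aryne dialkoxide 15 (not isolated), via monocyclised aryllithium alkoxide 16 (not isolated)
Conditions: LiTMP (4 equiv), THF, −78 °C to 0 °C; then aq NH4Cl
Reagents that add atoms: none
Why: LiTMP should first form the dialkoxide and then remove the most acidic ring proton (C-d–H between the two fluorines); the 2,6-difluoroaryllithium loses LiF to the 3-fluoroaryne 15, the neighbouring lithium alkoxide adds to the near aryne carbon to form the O–C-c bond, and the new C-d carbanion 16, again ortho to fluorine, expels the second fluoride so that the other alkoxide closes the second dihydrofuran on C-e before C-d is protonated. The closest known reaction types are the tandem aryne sequence of 2,6-dihaloaryl anions used for m-terphenyls and the intramolecular addition of alkoxides to arynes that gives dihydrobenzofurans and chromans. Both rings close 5-exo-dig on an aryne; no stereocentre is made, and C7′, C8′, C7″ and C8″ are kept because no bond to them is broken, so the trans,trans-meso array of 14 is carried into 17. The step needs regioselective addition to each aryne and O-addition in preference to amide addition or benzylic deprotonation: the two-atom tether from C-b (or C-f) allows only the five-membered closure, nucleophiles add to 3-fluoro- and 3-alkoxyarynes at the carbon meta to the heteroatom (exactly C-c and then C-e), the hindered amide is a poor aryne trap, and because 14 is meso it does not matter which fluoride leaves first.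

Step 12
Reactants: 17 meso bis(dihydrobenzofuran) silyl ether
Product: 18 meso (2S,3S,5R,6R)-4-[(E)-2-(4-hydroxyphenyl)ethenyl]-3,5-bis(3,5-dimethoxyphenyl)-2,6-bis(4-methoxyphenyl)-2,3,5,6-tetrahydrobenzo[1,2-b:5,4-b′]difuran
Conditions: TBAF (1.1 equiv), AcOH (1.1 equiv), THF, 0 °C
Reagents that add atoms: none
Why: Fluoride-mediated cleavage of the aryl silyl ether under buffered, non-acidic conditions, which should leave the acid-sensitive 4-hydroxystilbene untouched.

Step 13
Reactants: 18 meso 4-hydroxystilbene
Product: 20 hexa-O-methyl ether of the target with only the 4-hydroxyphenyl group at C7 free (7S,7′S,8′S,7″R,8″R), via para-quinone methide 19 (not isolated)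
Conditions: TRIP N-triflylphosphoramide (10 mol %; enantiomer chosen for the configuration of 20), toluene (0.005 M), 4 Å molecular sieves, 0 °C to rt (the sense of induction is to be assigned in the first experiment)
Reagents that add atoms: none
Why: Proposed new method: the chiral Brønsted acid should protonate the 4-hydroxystilbene at C8 to the para-quinone methide 19, held as a hydrogen-bonded chiral ion pair; one of the two enantiotopic dimethoxyphenyl rings (ring B) then attacks C7 in a 7-exo-trig Friedel–Crafts closure, the catalyst choosing the face of C7 and the substrate allowing each ring to close only with the C7 aryl group trans to the C7′ side of the ring fusion, so that face selection becomes ring selection and the meso compound is desymmetrised; the closest known reaction types are chiral phosphoric acid-catalysed enantioselective additions of arenes to para-quinone methides generated in situ from 4-hydroxystyrenes or 4-hydroxybenzyl alcohols, and the acid-mediated cyclisation of viniferin-type stilbenes to ampelopsin-type cycloheptanes.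

Step 14
Reactants: 20 hexa-O-methyl ether
Product: 21 target CNP0136963.1
Conditions: BBr3 (12 equiv), CH2Cl2, −78 °C to rt; then H2O
Reagents that add atoms: none
Why: Lewis acid-mediated cleavage of the six aryl methyl ethers with BBr3, the usual last step for permethylated resveratrol oligomers; the trans-dihydrofurans are the more stable ring diastereomers, so reversible benzylic ionisation should not change them.

**Compound list**

1 | 3,5-difluorotoluene | Cc1cc(F)cc(F)c1 | starting material
2 | 2,6-dibromo-3,5-difluorotoluene | Cc1c(Br)c(F)cc(F)c1Br | intermediate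
3 | 2,6-dibromo-3,5-difluorobenzyl bromide | BrCc1c(Br)c(F)cc(F)c1Br | intermediate
4 | diethyl (2,6-dibromo-3,5-difluorobenzyl)phosphonate | CCOP(=O)(Cc1c(Br)c(F)cc(F)c1Br)OCC | intermediate
5 | 4-hydroxybenzaldehyde | O=Cc1ccc(O)cc1 | starting material
6 | 4-(triisopropylsilyloxy)benzaldehyde | O=Cc1ccc(O[Si](C(C)C)(C(C)C)C(C)C)cc1 | intermediate
7 | (E)-2,6-dibromo-3,5-difluoro-4′-(triisopropylsilyloxy)stilbene | CC(C)[Si](C(C)C)(C(C)C)Oc1ccc(/C=C/c2c(Br)c(F)cc(F)c2Br)cc1 | intermediate
8 | 4′-methoxyacetophenone | CC(=O)c1ccc(OC)cc1 | starting material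
9 | 1-bromo-3,5-dimethoxybenzene | COc1cc(Br)cc(OC)c1 | starting material
10 | 2-(3,5-dimethoxyphenyl)-1-(4-methoxyphenyl)ethanone | COc1ccc(C(=O)Cc2cc(OC)cc(OC)c2)cc1 | intermediate
11 | racemic mono-arm ketone (ring X: C-a styryl, C-b CH(aryl)C(=O)aryl, C-c F, C-e F, C-f Br) | COc1ccc(C(=O)C(c2cc(OC)cc(OC)c2)c2c(F)cc(F)c(Br)c2/C=C/c2ccc(O[Si](C(C)C)(C(C)C)C(C)C)cc2)cc1 | intermediate
12 | (7′S,8′S)-alcohol of 11 | O[C@H](c1ccc(OC)cc1)[C@@H](c1cc(OC)cc(OC)c1)c1c(F)cc(F)c(Br)c1/C=C/c1ccc(O[Si](C(C)C)(C(C)C)C(C)C)cc1 | intermediate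
13 | hydroxy ketone (second arm as ketone on C-f, C8″ unassigned) | O[C@H](c1ccc(OC)cc1)[C@@H](c1cc(OC)cc(OC)c1)c1c(F)cc(F)c(C(c2cc(OC)cc(OC)c2)C(=O)c2ccc(OC)cc2)c1/C=C/c1ccc(O[Si](C(C)C)(C(C)C)C(C)C)cc1 | intermediate
14 | meso diol (7′S,8′S,7″R,8″R) | O[C@H](c1ccc(OC)cc1)[C@@H](c1cc(OC)cc(OC)c1)c1c(F)cc(F)c([C@@H](c2cc(OC)cc(OC)c2)[C@@H](O)c2ccc(OC)cc2)c1/C=C/c1ccc(O[Si](C(C)C)(C(C)C)C(C)C)cc1 | intermediate
15 | 3-fluoroaryne (C-c≡C-d) bis(lithium alkoxide) | [Li]O[C@H](c1ccc(OC)cc1)[C@@H](c1cc(OC)cc(OC)c1)C1=C(/C=C/c2ccc(O[Si](C(C)C)(C(C)C)C(C)C)cc2)C([C@@H](c2cc(OC)cc(OC)c2)[C@@H](O[Li])c2ccc(OC)cc2)=C(F)C#C1 | intermediate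
16 | monocyclised 7-lithio-6-fluoro-2,3-dihydrobenzofuran with the second arm as lithium alkoxide | [Li]O[C@@H](c1ccc(OC)cc1)[C@H](c1cc(OC)cc(OC)c1)c1c(F)c([Li])c2O[C@H](c3ccc(OC)cc3)[C@@H](c3cc(OC)cc(OC)c3)c2c1/C=C/c1ccc(O[Si](C(C)C)(C(C)C)C(C)C)cc1 | intermediate
17 | meso bis(trans-dihydrobenzofuran) stilbene, triisopropylsilyl ether | CC(C)[Si](C(C)C)(C(C)C)Oc1ccc(/C=C/c2c3c(cc4c2[C@@H](c2cc(OC)cc(OC)c2)[C@H](c2ccc(OC)cc2)O4)O[C@H](c2ccc(OC)cc2)[C@H]3c2cc(OC)cc(OC)c2)cc1 | intermediate
18 | meso bis(trans-dihydrobenzofuran) 4-hydroxystilbene | Oc1ccc(/C=C/c2c3c(cc4c2[C@@H](c2cc(OC)cc(OC)c2)[C@H](c2ccc(OC)cc2)O4)O[C@H](c2ccc(OC)cc2)[C@H]3c2cc(OC)cc(OC)c2)cc1 | intermediate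
19 | para-quinone methide of 18 (C7 exocyclic to the cyclohexadienone, C8 now CH2) | O=C1C=CC(=CCc2c3c(cc4c2[C@@H](c2cc(OC)cc(OC)c2)[C@H](c2ccc(OC)cc2)O4)O[C@H](c2ccc(OC)cc2)[C@H]3c2cc(OC)cc(OC)c2)C=C1 | intermediate
20 | hexa-O-methyl target, free 4-hydroxyphenyl at C7 (7S,7′S,8′S,7″R,8″R) | Oc1ccc([C@@H]2Cc3c4c(cc5c3[C@@H](c3cc(OC)cc(OC)c3)[C@H](c3ccc(OC)cc3)O5)O[C@H](c3ccc(OC)cc3)[C@H]4c3cc(OC)cc(OC)c32)cc1 | intermediate
21 | CNP0136963.1 (7S,7′S,8′S,7″R,8″R) | Oc1ccc([C@@H]2Cc3c4c(cc5c3[C@@H](c3cc(O)cc(O)c3)[C@H](c3ccc(O)cc3)O5)O[C@H](c3ccc(O)cc3)[C@H]4c3cc(O)cc(O)c32)cc1 | target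

**Step count and risks**

Total step count: 14. Longest linear sequence: 12 steps (1 → 2 → 3 → 4 → 7 → 11 → 12 → 13 → 14 → 17 → 18 → 20 → 21).

Steps most likely to fail:

1. Step 13 (proposed new method). What may go wrong: the catalyst may differentiate the two enantiotopic rings poorly (low enantioselectivity), or the quinone methide may react intermolecularly. The fallback uses known chemistry and closes the cycloheptane before the second resorcinol ring exists, so only one ring can attack and C7 is set by the existing dihydrofuran (the known acid-mediated viniferin-to-ampelopsin closure). It sets out from 12. NaH in DMF at 80 °C should close the first dihydrofuran by direct fluoride displacement to the bromo fluoro dihydrobenzofuran stilbene F1. Catalytic TfOH in CH2Cl2 at −40 °C should protonate the stilbene and let ring B close the seven-membered ring trans to the C7′ side, giving tetracycle F2. Pd-catalysed α-arylation with 10 (as in step 9) gives ketone F3. Transfer hydrogenation with the (R,R)-catalyst (as in step 10) gives alcohol F4. NaH in DMF closes the second dihydrofuran to silyl ether F5, and TBAF/AcOH then gives 20, where the route is rejoined.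

2. Step 11 (key step). What may go wrong: the amide base may add to the aryne, or benzylic deprotonation at C8′ may be followed by β-elimination of the aryloxide, reopening a closed ring. The fallback closes the two rings in separate operations by addition–elimination instead of arynes. It sets out from 12. NaH in DMF gives the monocyclised bromide (the same bromo fluoro dihydrobenzofuran stilbene F1 as above). α-Arylation with 10 gives keto dihydrobenzofuran F6, transfer hydrogenation with the (R,R)-catalyst gives hydroxy dihydrobenzofuran F7, and a second NaH/DMF fluoride displacement comes back to the route at 17.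

3. Step 8 (and its mirror image, step 10). What may go wrong: epimerisation at C8′ may be slow, or hydride delivery may follow the wrong Felkin–Anh preference, giving poor diastereoselectivity. Because 17 is meso, only relative configuration matters before step 13, so the fallback is achiral and two-directional. It sets out from 7. Double α-arylation with two equivalents of 10 gives bis-ketone F8. Reduction with NaBH4/CeCl3 in MeOH at −40 °C under Felkin–Anh control should give 14 together with its racemic C2-symmetric diastereomer F9, which is removed by chromatography. The route is rejoined at 14.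

**Further compounds**

F1 | step 13 | (2S,3S)-5-bromo-6-fluoro dihydrobenzofuran stilbene (first ring closed, silyl ether) | CC(C)[Si](C(C)C)(C(C)C)Oc1ccc(/C=C/c2c(Br)c(F)cc3O[C@H](c4ccc(OC)cc4)[C@@H](c4cc(OC)cc(OC)c4)c23)cc1
F2 | step 13 | bromo fluoro tetracycle (cycloheptane closed, 7S,7′S,8′S, silyl ether) | CC(C)[Si](C(C)C)(C(C)C)Oc1ccc([C@@H]2Cc3c4c(cc(F)c3Br)O[C@H](c5ccc(OC)cc5)[C@H]4c5cc(OC)cc(OC)c52)cc1
F3 | step 13 | tetracycle with the second arm as ketone on C-f (C8″ unassigned) | CC(C)[Si](C(C)C)(C(C)C)Oc1ccc([C@@H]2Cc3c4c(cc(F)c3C(c3cc(OC)cc(OC)c3)C(=O)c3ccc(OC)cc3)O[C@H](c5ccc(OC)cc5)[C@H]4c5cc(OC)cc(OC)c52)cc1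
F4 | step 13 | tetracycle with the (7″R,8″R)-alcohol arm on C-f | CC(C)[Si](C(C)C)(C(C)C)Oc1ccc([C@@H]2Cc3c4c(cc(F)c3[C@@H](c3cc(OC)cc(OC)c3)[C@@H](O)c3ccc(OC)cc3)O[C@H](c5ccc(OC)cc5)[C@H]4c5cc(OC)cc(OC)c52)cc1
F5 | step 13 | triisopropylsilyl ether of 20 | CC(C)[Si](C(C)C)(C(C)C)Oc1ccc([C@@H]2Cc3c4c(cc5c3[C@@H](c3cc(OC)cc(OC)c3)[C@H](c3ccc(OC)cc3)O5)O[C@H](c3ccc(OC)cc3)[C@H]4c3cc(OC)cc(OC)c32)cc1
F6 | step 11 | monocyclised stilbene with the second arm as ketone on C-f (C8″ unassigned) | CC(C)[Si](C(C)C)(C(C)C)Oc1ccc(/C=C/c2c(C(c3cc(OC)cc(OC)c3)C(=O)c3ccc(OC)cc3)c(F)cc3O[C@H](c4ccc(OC)cc4)[C@@H](c4cc(OC)cc(OC)c4)c23)cc1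
F7 | step 11 | monocyclised stilbene with the (7″R,8″R)-alcohol arm on C-f | CC(C)[Si](C(C)C)(C(C)C)Oc1ccc(/C=C/c2c([C@@H](c3cc(OC)cc(OC)c3)[C@@H](O)c3ccc(OC)cc3)c(F)cc3O[C@H](c4ccc(OC)cc4)[C@@H](c4cc(OC)cc(OC)c4)c23)cc1
F8 | step 8 | bis-ketone from double α-arylation of 7 (C8′ and C8″ unassigned) | COc1ccc(C(=O)C(c2cc(OC)cc(OC)c2)c2c(F)cc(F)c(C(c3cc(OC)cc(OC)c3)C(=O)c3ccc(OC)cc3)c2/C=C/c2ccc(O[Si](C(C)C)(C(C)C)C(C)C)cc2)cc1
F9 | step 8 | C2-symmetric diol, racemic (the S,S,S,S enantiomer is drawn) | O[C@H](c1ccc(OC)cc1)[C@@H](c1cc(OC)cc(OC)c1)c1c(F)cc(F)c([C@H](c2cc(OC)cc(OC)c2)[C@H](O)c2ccc(OC)cc2)c1/C=C/c1ccc(O[Si](C(C)C)(C(C)C)C(C)C)cc1
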